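My unit was the fraction of the G charged, which I followed as G, as D (monomer built into chains) and as E (G lost by the side step).

G 0.011 M; J 55 µM; L 29 µM; time 4.0 min

    G + J → X + D (k1 = 93.8 M⁻¹ s⁻¹)
    G + X → D + X, rate k2*[X]*[G] (k2 = 1950 M⁻¹ s⁻¹)
    D + X → G + X, rate k3*[X] as long as [D] is above zero (k3 = 1.43 s⁻¹)
    J + L → J.L (k4 = 3.22 × 10⁵ M⁻¹ s⁻¹)
    J → Q (k5 = 1.73 × 10⁻⁵ s⁻¹)
    G → E (k6 = 0.00561 s⁻¹)

1. whether the average number of monomer units in a chain (chains begun, living or dead) reaches 100 by 4.0 min (no / yes)
2. average number of monomer units in a chain (chains begun, living or dead) at 4.0 min

At the start L took each J at 9.34 s⁻¹ and G at 1.03 s⁻¹, so L was faster. But J was charged in excess of L, so I counted one J lost per L and took the living chains X as 0.236 % of the G charged.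

The chains add G at a rate that follows G and give it back at a rate that does not. The chain count cancels, so the two steps balance at the balance share, k3 over k2 times the G charged: 6.67 %, the usual equilibrium monomer level.

But G also leaks to E. Growth took G at 0.0507 s⁻¹, faster than the leak at 0.00561 s⁻¹, so I put the resting G a little lower, at 6.00 %.

Summing the leak over the fall and the rest of the run gave E as 17.4 %. D was then what remained, and dividing it by the chains gave me 324 units. A length of 100 needed D at 23.6 %, less than that remainder, so I said yes.

The forecast also said yes, with 322 units, as the "leak bleeds the polymer down".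

The run gave yes, with the length reached at 0.112 min, and 322 units at 4.0 min.

In this flask D was made 3.39 times as fast as it was used up at 0.526 min, each step taken net, but at 4.00 min the same ratio read 0.900, which is also what the 6.00 % of G left comes to when held against the balance share: 0.900. D, as a share of the G charged, went from 80.1 % at 2.00 min to 76.2 % at 4.00 min, while E rose from 13.8 % to 17.8 %.

The rate constants were chosen freely; the run is a simulation.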